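**Plan**

Numbering of the target core (2H-chromene-4,7-dione): O1, C2, C3, C4, C4a, C5(OH), C6, C7(=O), C8, C8a. Ring A is the cyclohexadienone, ring B the dihydropyranone.

1. Retrosynthesis: ester hydrolysis and the prenyl C=C (Wittig) are cut first; ring A is then opened at C6–C7 and C8–C8a, giving sulfonyl-dihydropyranone 26 (ring B with the side chain) and lactone 9 (C7, C8, the cyclobutylmethyl group and the masked prenyl carbons).
2. Enabling feature: C8 is the α-carbon of the C7 ketone and also the substituent on C8a of the vinylogous ester O1–C8a=C4a–C4=O; C6 is α to the C5 enol carbon; the prenyl CH2–CH on C8 sits where C4–C5 of a γ-lactone with carbonyl C7 would lie.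
3. Forward: ring B is built first (aldol unit, glutaric hemiester, CS2 carbon as C8a); lactone 9 is made from (+)-verbenone and a menthyloxy-butyrolactone; ring A closes in the Michael–Claisen union of 9 and 26; Wittig olefination and ester hydrolysis finish.
4. Stereochemistry: cyclobutane from (1R,5R)-verbenone; C2/C3 from an Evans syn aldol; side-chain centre from quinine-mediated anhydride desymmetrisation; quaternary C8 from the (5S)-acetal carbon of the lactone (attack anti to the menthyloxy group), which then leaves as menthol and unveils the aldehyde.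

Key step: step 16

Remarks on the chemistry (assumptions):
- (1R,5R)-(+)-Verbenone and (5S)-5-(d-menthyloxy)furan-2(5H)-one, the enantiomers of the more common commercial forms, are taken as purchasable.
- Quinine is assumed to open 3-propylglutaric anhydride in the same sense as its 3-isobutyl analogue; if the hemiester proves to be (S), quinidine is used instead.
- Lactone 9 is carried as a mixture of C3 epimers (major one drawn); this centre is planarised in step 16.

**Route**

Step 1
Reactants: 1 (1R,5R)-(+)-verbenone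
Product: 2 (1R,3S)-3-acetyl-2,2-dimethylcyclobutane-1-carboxylic acid (cis-pinononic acid)
Conditions: RuCl3 hydrate (cat.), NaIO4, CCl4/MeCN/H2O, rt
Reagents that add atoms: sodium periodate, [Na+].[O-]I(=O)(=O)=O
Why: RuO4-mediated oxidative cleavage of the enone C=C with loss of the former C3 as CO2 is the established route from verbenone to cis-pinononic acid, and both ring stereocentres come unchanged from the terpene.

Step 2
Reactants: 2 cis-pinononic acid
Product: 3 (1R,3R)-2,2-dimethyl-3-(prop-1-en-2-yl)cyclobutane-1-carboxylic acid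
Conditions: Ph3PCH3Br, KOtBu (2.5 equiv each), THF, 0 °C → rt; aq. HCl work-up
Reagents that add atoms: methyltriphenylphosphonium bromide, C[P+](c1ccccc1)(c1ccccc1)c1ccccc1.[Br-]
Why: Wittig methylenation of the methyl ketone (the carboxylate formed first is inert) should be faster than enolisation, so the cis ring configuration is kept.

Step 3
Reactants: 3 isopropenyl acid
Product: 4 [(1R,3R)-2,2-dimethyl-3-(prop-1-en-2-yl)cyclobutyl]methanol
Conditions: LiAlH4, Et2O, 0 °C → rt
Reagents that add atoms: none
Why: Hydride reduction of the acid to the primary alcohol leaves the isolated 1,1-disubstituted alkene and both stereocentres untouched.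

Step 4
Reactants: 4 cyclobutylmethanol
Product: 5 [(1R,3R)-2,2-dimethyl-3-(prop-1-en-2-yl)cyclobutyl]methyl trifluoromethanesulfonate
Conditions: Tf2O, pyridine, CH2Cl2, −78 → −40 °C; filtered cold and used at once
Reagents that add atoms: triflic anhydride, O=S(=O)(OS(=O)(=O)C(F)(F)F)C(F)(F)F
Why: O-sulfonylation gives a leaving group reactive enough for SN2 displacement at the β-branched carbon.

Step 5
Reactants: 6 (5S)-5-[(1S,2R,5S)-menthyloxy]furan-2(5H)-one
Product: 7 (5S)-5-[(1S,2R,5S)-menthyloxy]dihydrofuran-2(3H)-one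
Conditions: H2 (1 atm), Pd/C, EtOAc, rt
Reagents that add atoms: none
Why: Catalytic hydrogenation saturates the butenolide C=C without touching the acetal stereocentre.

Step 6
Reactants: 7 menthyloxy lactone; 5 cyclobutylmethyl triflate
Product: 9 (5S)-3-{[(1S,3R)-2,2-dimethyl-3-(prop-1-en-2-yl)cyclobutyl]methyl}-5-[(1S,2R,5S)-menthyloxy]dihydrofuran-2(3H)-one, via lithium enolate 8 (not isolated)
Conditions: LDA, THF, −78 °C; then 5, −78 → −30 °C
Reagents that add atoms: none
Why: SN2 alkylation of the lactone enolate by the primary triflate should enter mainly anti to the acetal alkoxy group, but the new α-centre is of no consequence because step 16 planarises it.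

Step 7
Reactants: 10 (4S)-4-benzyl-3-propanoyloxazolidin-2-one; 11 acetaldehyde
Product: 13 (4S)-4-benzyl-3-[(2S,3R)-3-hydroxy-2-methylbutanoyl]oxazolidin-2-one, via boron enolate 12 (not isolated)
Conditions: n-Bu2BOTf, i-Pr2NEt, CH2Cl2, −78 → 0 °C; MeCHO, −78 → 0 °C; pH 7 buffer, MeOH, H2O2
Reagents that add atoms: none
Why: Evans syn aldol through the Z-boron enolate and a Zimmerman–Traxler chair, the (S)-benzyl auxiliary setting the (2S,3R) centres that become C3 and C2 of ring B.

Step 8
Reactants: 13 aldol adduct
Product: 14 (2S,3R)-3-hydroxy-N-methoxy-N,2-dimethylbutanamide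
Conditions: MeNHOMe·HCl, AlMe3, CH2Cl2, −10 → 0 °C; 1 M aq. HCl work-up
Reagents that add atoms: N,O-dimethylhydroxylamine hydrochloride, CNOC.Cl
Why: Aluminium-amide transamidation of the imide to the Weinreb amide is standard for Evans aldol adducts and does not touch the α-centre.

Step 9
Reactants: 14 hydroxy Weinreb amide
Product: 15 (2S,3R)-N-methoxy-N,2-dimethyl-3-(triethylsilyloxy)butanamide
Conditions: TESCl, imidazole, DMF, 0 °C → rt
Reagents that add atoms: chlorotriethylsilane, CC[Si](Cl)(CC)CC
Why: Silylation masks the secondary alcohol for the organometallic and enolate steps that follow.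

Step 10
Reactants: 15 silyl ether
Product: 16 (3S,4R)-3-methyl-4-(triethylsilyloxy)pentan-2-one
Conditions: MeMgBr, THF, 0 °C; aq. NH4Cl
Reagents that add atoms: methylmagnesium bromide, C[Mg]Br
Why: Weinreb ketone synthesis stops at the methyl ketone through the chelated tetrahedral intermediate, without epimerisation.

Step 11
Reactants: 17 3-propylglutaric anhydride
Product: 18 (3R)-3-(2-methoxy-2-oxoethyl)hexanoic acid
Conditions: quinine (1.1 equiv), MeOH (3 equiv), toluene, −50 °C; 1 M aq. HCl wash (quinine recovered)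
Reagents that add atoms: methanol, CO
Why: Alkaloid-mediated desymmetrising methanolysis of the prochiral anhydride differentiates the enantiotopic carbonyl groups and sets the propyl-bearing centre.

Step 12
Reactants: 16 methyl ketone; 18 hemiester
Product: 21 methyl (3R,8S,9R)-8-methyl-5,7-dioxo-3-propyl-9-(triethylsilyloxy)decanoate, via acyl imidazole 19 (not isolated), via lithium enolate 20 (not isolated)
Conditions: 18, CDI, THF, rt; separately 16, LiHMDS (3.2 equiv), THF, −78 °C; combine, −78 → −30 °C; aq. NH4Cl
Reagents that add atoms: none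
Why: Crossed Claisen C-acylation of the kinetic methyl-side enolate by the acyl imidazole gives the 1,3-diketone, stored as its diketonate by the excess base so that the α-stereocentre is not enolised.

Step 13
Reactants: 21 1,3-diketone
Product: 23 methyl (3R,8S,9R)-6-[bis(methylsulfanyl)methylidene]-8-methyl-5,7-dioxo-3-propyl-9-(triethylsilyloxy)decanoate, via dipotassium dithiolate 22 (not isolated)
Conditions: K2CO3 (2.2 equiv), CS2, DMF, 0 °C → rt; then MeI (2.2 equiv)
Reagents that add atoms: carbon disulfide, S=C=S; iodomethane, CI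
Why: Standard α-oxoketene dithioacetal formation at the active methylene brings in the future C8a at the carboxyl oxidation level.

Step 14
Reactants: 23 ketene dithioacetal
Product: 25 methyl (3R)-3-{2-[(2R,3S)-2,3-dimethyl-6-(methylsulfanyl)-4-oxo-3,4-dihydro-2H-pyran-5-yl]-2-oxoethyl}hexanoate, via hydroxy dithioacetal 24 (not isolated)
Conditions: HF·pyridine, pyridine/THF, 0 °C → rt; then PPTS (cat.), toluene, 50 °C, N2 sweep
Reagents that add atoms: none
Why: Desilylation frees the alcohol, which closes ring B by intramolecular addition–elimination at the dithioacetal carbon (6-endo-trig, as in 2-methylthiochromone synthesis); the cis-dimethyl centres are not involved.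

Step 15
Reactants: 25 methylsulfanyl pyranone
Product: 26 methyl (3R)-3-{2-[(2R,3S)-6-(methanesulfonyl)-2,3-dimethyl-4-oxo-3,4-dihydro-2H-pyran-5-yl]-2-oxoethyl}hexanoate
Conditions: mCPBA (2.2 equiv), NaHCO3, CH2Cl2, 0 °C → rt
Reagents that add atoms: 3-chloroperoxybenzoic acid, O=C(OO)c1cccc(Cl)c1
Why: Sulfide-to-sulfone oxidation turns the thioether into a far better leaving group on the doubly acyl-activated carbon; the electron-poor C=C is inert to the peracid.

Step 16
Reactants: 9 cyclobutylmethyl menthyloxy lactone; 26 sulfonyl pyranone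
Product: 29 methyl (3S)-3-[(2R,3S,8S)-8-{[(1S,3R)-2,2-dimethyl-3-(prop-1-en-2-yl)cyclobutyl]methyl}-5-hydroxy-2,3-dimethyl-4,7-dioxo-8-(2-oxoethyl)-3,4,7,8-tetrahydro-2H-chromen-6-yl]hexanoate, via lithium enolate 27 (not isolated), via addition–elimination adduct 28 (not isolated)
Conditions: 9 (1.05 equiv), LDA (1.0 equiv), THF, −78 °C; 26, −78 °C; then LiHMDS (1.2 equiv), −78 → 0 °C; 0.5 M aq. HCl, 0 °C
Reagents that add atoms: none
Why: The ring-fixed enolate 27 adds to C6 of pyranone 26, the carbon activated by both the ring ketone and the acyl ketone, and methanesulfinate leaves to give 28 with the quaternary carbon in place; the second base enolises the acyl CH2, which acylates the lactone carbonyl, and the expelled hemiacetal alkoxide collapses to the aldehyde and menthoxide, which is quenched by the acidic trione just formed, making the cascade irreversible. The closest known reaction type is the Michael–Claisen (Michael–Dieckmann) annulation of ester and lactone enolates with enones, combined with the addition–elimination known for 2-sulfonylchromones and α-oxoketene dithioacetals. Ring A closes by a 6-(enolexo)-exo-trig Dieckmann acylation, the acyl group and the new quaternary carbon being held cis across the pyranone C5=C6 bond. The quaternary stereocentre is controlled by the acetal carbon C5 of the lactone: the five-membered ring fixes the enolate geometry and the electrophile should enter anti to the pseudoaxial menthyloxy group (1,3-induction as in the dialkylation of γ-substituted butyrolactones), which with the (5S)-acetal gives the configuration of the target. The step needs C–C bond formation to outrun proton transfer from the acyl CH2 of 26 and attack at C6 in preference to a carbonyl group; the sulfonyl group on the push–pull carbon is meant to secure both at −78 °C, and the ring-fusion regiochemistry is fixed because the ring oxygen already sits on the electrophilic carbon.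

Step 17
Reactants: 29 trione aldehyde
Product: 30 methyl (3S)-3-[(2R,3S,8R)-8-{[(1S,3R)-2,2-dimethyl-3-(prop-1-en-2-yl)cyclobutyl]methyl}-5-hydroxy-2,3-dimethyl-8-(3-methylbut-2-en-1-yl)-4,7-dioxo-3,4,7,8-tetrahydro-2H-chromen-6-yl]hexanoate
Conditions: i-PrPPh3I, KHMDS (2.5 equiv each), THF, 0 °C; then 29, −78 → 0 °C; pH 4 buffer
Reagents that add atoms: isopropyltriphenylphosphonium iodide, CC(C)[P+](c1ccccc1)(c1ccccc1)c1ccccc1.[I-]
Why: Wittig olefination with the unstabilised isopropylidene ylide converts the aldehyde into the prenyl group while the trione, stored as its enolate by the first equivalent of ylide, and the methyl ester stay inert.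

Step 18
Reactants: 30 methyl ester
Product: 31 target acid, (3S)-3-[(2R,3S,8R)-8-{[(1S,3R)-2,2-dimethyl-3-(prop-1-en-2-yl)cyclobutyl]methyl}-5-hydroxy-2,3-dimethyl-8-(3-methylbut-2-en-1-yl)-4,7-dioxo-3,4,7,8-tetrahydro-2H-chromen-6-yl]hexanoic acid
Conditions: LiOH·H2O (4 equiv), THF/MeOH/H2O, 0 °C → rt; cold 0.5 M aq. HCl to pH 3
Reagents that add atoms: lithium hydroxide, [Li+].[OH-]
Why: Saponification of the unhindered methyl ester; the substrate is present as the vinylogous-acid anion, which lowers the acidity of H-3, so the cis-2,3-dimethyl unit should survive, and any enol lactone formed would be reopened by hydroxide.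

**Compound list**

1 | (1R,5R)-(+)-verbenone | CC1=CC(=O)[C@@H]2C[C@H]1C2(C)C | starting material
2 | (1R,3S)-3-acetyl-2,2-dimethylcyclobutane-1-carboxylic acid | CC(=O)[C@H]1C[C@@H](C(=O)O)C1(C)C | intermediate
3 | (1R,3R)-2,2-dimethyl-3-(prop-1-en-2-yl)cyclobutane-1-carboxylic acid | C=C(C)[C@H]1C[C@@H](C(=O)O)C1(C)C | intermediate
4 | [(1R,3R)-2,2-dimethyl-3-(prop-1-en-2-yl)cyclobutyl]methanol | C=C(C)[C@H]1C[C@@H](CO)C1(C)C | intermediate
5 | [(1R,3R)-2,2-dimethyl-3-(prop-1-en-2-yl)cyclobutyl]methyl triflate | C=C(C)[C@H]1C[C@@H](COS(=O)(=O)C(F)(F)F)C1(C)C | intermediate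
6 | (5S)-5-[(1S,2R,5S)-menthyloxy]furan-2(5H)-one | O=C1C=C[C@@H](O[C@H]2C[C@@H](C)CC[C@@H]2C(C)C)O1 | starting material
7 | (5S)-5-[(1S,2R,5S)-menthyloxy]dihydrofuran-2(3H)-one | O=C1CC[C@@H](O[C@H]2C[C@@H](C)CC[C@@H]2C(C)C)O1 | intermediate
8 | lithium enolate of 7 (not isolated) | [Li+].[O-]C1=CC[C@@H](O[C@H]2C[C@@H](C)CC[C@@H]2C(C)C)O1 | intermediate
9 | (5S)-3-(cyclobutylmethyl)-5-menthyloxy lactone (3,5-trans epimer drawn; 3-epimer carried along) | C=C(C)[C@H]1C[C@@H](C[C@@H]2C[C@@H](O[C@H]3C[C@@H](C)CC[C@@H]3C(C)C)OC2=O)C1(C)C | intermediate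
10 | (4S)-4-benzyl-3-propanoyloxazolidin-2-one | CCC(=O)N1[C@@H](Cc2ccccc2)COC1=O | starting material
11 | acetaldehyde | CC=O | starting material
12 | (Z)-dibutylboron enolate of 10 (not isolated) | C/C=C(\OB(CCCC)CCCC)N1[C@@H](Cc2ccccc2)COC1=O | intermediate
13 | (4S)-4-benzyl-3-[(2S,3R)-3-hydroxy-2-methylbutanoyl]oxazolidin-2-one | C[C@@H](O)[C@H](C)C(=O)N1[C@@H](Cc2ccccc2)COC1=O | intermediate
14 | (2S,3R)-3-hydroxy-N-methoxy-N,2-dimethylbutanamide | C[C@@H](O)[C@H](C)C(=O)N(C)OC | intermediate
15 | (2S,3R)-N-methoxy-N,2-dimethyl-3-(triethylsilyloxy)butanamide | CC[Si](CC)(CC)O[C@H](C)[C@H](C)C(=O)N(C)OC | intermediate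
16 | (3S,4R)-3-methyl-4-(triethylsilyloxy)pentan-2-one | CC[Si](CC)(CC)O[C@H](C)[C@H](C)C(C)=O | intermediate
17 | 3-propylglutaric anhydride | CCCC1CC(=O)OC(=O)C1 | starting material
18 | (3R)-3-(2-methoxy-2-oxoethyl)hexanoic acid | CCC[C@H](CC(=O)O)CC(=O)OC | intermediate
19 | acyl imidazole of 18 (not isolated) | CCC[C@H](CC(=O)n1ccnc1)CC(=O)OC | intermediate
20 | lithium enolate of 16, methyl side (not isolated) | CC[Si](CC)(CC)O[C@H](C)[C@H](C)C(=C)[O-].[Li+] | intermediate
21 | methyl (3R,8S,9R)-8-methyl-5,7-dioxo-3-propyl-9-(triethylsilyloxy)decanoate | CC[Si](CC)(CC)O[C@H](C)[C@H](C)C(=O)CC(=O)C[C@@H](CCC)CC(=O)OC | intermediate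
22 | dipotassium ketene dithiolate of 21 (not isolated) | CC[Si](CC)(CC)O[C@H](C)[C@H](C)C(=O)C(=C([S-])[S-])C(=O)C[C@@H](CCC)CC(=O)OC.[K+].[K+] | intermediate
23 | bis(methylsulfanyl)methylidene diketone | CC[Si](CC)(CC)O[C@H](C)[C@H](C)C(=O)C(=C(SC)SC)C(=O)C[C@@H](CCC)CC(=O)OC | intermediate
24 | 9-hydroxy ketene dithioacetal (not isolated) | C[C@@H](O)[C@H](C)C(=O)C(=C(SC)SC)C(=O)C[C@@H](CCC)CC(=O)OC | intermediate
25 | 6-(methylsulfanyl)dihydropyranone | CCC[C@@H](CC(=O)OC)CC(=O)C1=C(SC)O[C@H](C)[C@H](C)C1=O | intermediate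
26 | 6-(methanesulfonyl)dihydropyranone | CCC[C@@H](CC(=O)OC)CC(=O)C1=C(S(C)(=O)=O)O[C@H](C)[C@H](C)C1=O | intermediate
27 | lithium enolate of 9 (not isolated) | C=C(C)[C@H]1C[C@@H](CC2=C([O-])O[C@H](O[C@H]3C[C@@H](C)CC[C@@H]3C(C)C)C2)C1(C)C.[Li+] | intermediate
28 | addition–elimination adduct, lactone with quaternary C3 (not isolated) | C=C(C)[C@H]1C[C@@H](C[C@]2(C[C@@H](O[C@H]4C[C@@H](C)CC[C@@H]4C(C)C)OC2=O)C3=C(C(=O)C[C@@H](CCC)CC(=O)OC)C(=O)[C@@H](C)[C@@H](C)O3)C1(C)C | intermediate
29 | 8-(2-oxoethyl) trione methyl ester | C=C(C)[C@H]1C[C@@H](C[C@@]2(CC=O)C(=O)C([C@@H](CCC)CC(=O)OC)=C(O)C3=C2O[C@H](C)[C@H](C)C3=O)C1(C)C | intermediate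
30 | methyl ester of the target | C=C(C)[C@H]1C[C@@H](C[C@@]2(CC=C(C)C)C(=O)C([C@@H](CCC)CC(=O)OC)=C(O)C3=C2O[C@H](C)[C@H](C)C3=O)C1(C)C | intermediate
31 | target acid CNP0364345.1 | C=C(C)[C@H]1C[C@@H](C[C@@]2(CC=C(C)C)C(=O)C([C@@H](CCC)CC(=O)O)=C(O)C3=C2O[C@H](C)[C@H](C)C3=O)C1(C)C | target

**Totals and risks**

Total step count: 18. Longest linear sequence: 11 steps (steps 7–10 and 12–18, from imide 10).

Steps most likely to fail:

Step 16. Proton transfer from the acyl methylene of 26 to the hindered enolate 27, or erosion of facial control at the quaternary carbon, may outrun the conjugate addition. The fallback gives up stereocontrol at C8 and uses classical chemistry; it sets out from triflate 5 and sulfone 26. The lithium enolate of methyl acetate (LDA, THF, −78 °C) is alkylated with 5 to give methyl 3-[(1R,3R)-2,2-dimethyl-3-(prop-1-en-2-yl)cyclobutyl]propanoate F1. The unhindered enolate of F1 undergoes the same Michael–Claisen annulation with 26 (LDA, then LiHMDS, THF, −78 → 0 °C), and the product, now carrying hydrogen on C8, aromatises to the 8-(cyclobutylmethyl)-5,7-dihydroxychromanone ester F2. Dearomatising C-prenylation of F2 at C8 (prenyl bromide, NaOMe, MeOH, 0 °C), the classical alkylation of acylphloroglucinols, should give ester 30 together with its C8 epimer, to be separated by HPLC. The route is rejoined at 30.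

Step 17. The strongly basic, hindered ylide may deprotonate C3 next to the pyranone carbonyl (epimerisation of the cis-dimethyl unit by enolisation or ring opening and reclosure) faster than it olefinates the aldehyde, which may be masked as a cyclic hemiacetal with the enol. The fallback sets out from aldehyde 29. Non-basic Takai–Lombardo methylenation (Zn, CH2Br2, TiCl4, THF/CH2Cl2, 0 °C) gives the 8-allyl trione ester F3. Cross-metathesis of F3 with 2-methyl-2-butene (second-generation Grubbs catalyst, CH2Cl2, 40 °C) converts allyl into prenyl; the isopropenyl group is too hindered to take part. The route is rejoined at 30.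

Step 6. Slow SN2 displacement at the β-branched cyclobutylmethyl carbon may allow ionisation and ring expansion of the triflate or fragmentation of the acetal-lactone enolate. The fallback sets out from alcohol 4 and lactone 7. Oxidation of 4 (Dess–Martin periodinane, NaHCO3, CH2Cl2) gives (1R,3R)-2,2-dimethyl-3-(prop-1-en-2-yl)cyclobutane-1-carbaldehyde F4. Aldol addition of enolate 8 to F4 (THF, −78 °C) gives the β-hydroxy lactone F5. Mesylation and elimination (MsCl, Et3N; then DBU) give the (E)-alkylidene lactone F6. Conjugate reduction with [(Ph3P)CuH]6 saturates only the conjugated C=C, and the route is rejoined at 9.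

Further compounds
F1 | step 16 | methyl 3-[(1R,3R)-2,2-dimethyl-3-(prop-1-en-2-yl)cyclobutyl]propanoate | C=C(C)[C@H]1C[C@@H](CCC(=O)OC)C1(C)C
F2 | step 16 | methyl (3S)-3-[(2R,3S)-8-{[(1S,3R)-2,2-dimethyl-3-(prop-1-en-2-yl)cyclobutyl]methyl}-5,7-dihydroxy-2,3-dimethyl-4-oxo-3,4-dihydro-2H-chromen-6-yl]hexanoate | C=C(C)[C@H]1C[C@@H](Cc2c(O)c([C@@H](CCC)CC(=O)OC)c(O)c3c2O[C@H](C)[C@H](C)C3=O)C1(C)C
F3 | step 17 | 8-allyl analogue of 30 (prop-2-en-1-yl in place of prenyl) | C=C(C)[C@H]1C[C@@H](C[C@@]2(CC=C)C(=O)C([C@@H](CCC)CC(=O)OC)=C(O)C3=C2O[C@H](C)[C@H](C)C3=O)C1(C)C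
F4 | step 6 | (1R,3R)-2,2-dimethyl-3-(prop-1-en-2-yl)cyclobutane-1-carbaldehyde | C=C(C)[C@H]1C[C@@H](C=O)C1(C)C
F5 | step 6 | (5S)-3-[hydroxy(cyclobutyl)methyl]-5-menthyloxy lactone (mixture at the two new centres) | C=C(C)[C@H]1C[C@@H](C(O)C2C[C@@H](O[C@H]3C[C@@H](C)CC[C@@H]3C(C)C)OC2=O)C1(C)C
F6 | step 6 | (5S,E)-3-(cyclobutylmethylidene)-5-menthyloxy lactone | C=C(C)[C@H]1C[C@@H](/C=C2\C[C@@H](O[C@H]3C[C@@H](C)CC[C@@H]3C(C)C)OC2=O)C1(C)C
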